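**Retrosynthetic overview**

1. The target is an ester of two mirror-image 2-benzoxepin-1-ones: half A (5aS,6R,9S,9aS; free diol, C4 carboxyl esterified) and half B (5aR,6S,9R,9aR; free C4 acid, C9 CH2O acylated). The plan rests on one feature of each half: on C9 the CH2O carbon is cis to the lactone carbonyl carbon C1 on C9a, and the tertiary hydroxyl is trans to it.
2. Last disconnections: the ester between the halves (acid 22 plus the primary hydroxyl of diol 37), then in each half the seven-membered lactone, opened at C4=C5 (ring-closing metathesis) and at O2–C3 (carboxylate alkylation with tert-butyl 2-(bromomethyl)prop-2-enoate).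
3. Key disconnection: the C9–CH2 bond is made from C1 itself. SmI2 reduction of the iodomethyl ester of the C9-keto acid closes a temporary cis-fused γ-lactone (C1–O–CH2–C9), which is later opened to give the CH2OH and the C1 carboxyl.
4. The keto ester comes from cryptone by trans conjugate vinylation (C5a), enolate carboxylation (C9a), chloromethyl ester formation and iodide exchange; both hands of cryptone come from organocatalytic Michael addition and aldol condensation.
5. Ring order in each series: cyclohexenone, temporary γ-lactone, seven-membered lactone. Steps 1–11 give half A, steps 12–22 repeat them on the enantiomer for half B (step 18 is the mirror image of the key step), and steps 23–24 join and unmask.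

Key step: step 7

Assumption: the (R)-prolinol ether catalyst is taken to give the (2R)-aldehyde (enone adds to the enamine face away from the diarylmethyl group); if the sense proves opposite, the two catalysts are exchanged between the series.

**Route**

Step 1
Reactants: 1 3-methylbutanal; 2 but-3-en-2-one
Product: 3 (2R)-5-oxo-2-(propan-2-yl)hexanal
Conditions: (R)-2-[methoxy(diphenyl)methyl]pyrrolidine (5 mol%), ethyl 3,4-dihydroxybenzoate (20 mol%), neat, 4 °C
Reagents that add atoms: none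
Why: Enamine-catalysed Michael addition in which the enone should add to the enamine face remote from the diphenyl(methoxy)methyl group, setting the future C6 centre as R.

Step 2
Reactants: 3 (2R)-5-oxo-2-(propan-2-yl)hexanal
Product: 4 (4R)-4-(propan-2-yl)cyclohex-2-en-1-one
Conditions: LiOH (cat.), i-PrOH, rt
Reagents that add atoms: none
Why: Intramolecular aldol condensation of the methyl ketone enolate onto the aldehyde closes the cyclohexenone, the mild base being chosen so that the α-branched centre is not epimerised before closure.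

Step 3
Reactants: 4 (4R)-4-(propan-2-yl)cyclohex-2-en-1-one; 5 vinylmagnesium bromide
Product: 6 trimethyl{[(3R,4R)-3-ethenyl-4-(propan-2-yl)cyclohex-1-en-1-yl]oxy}silane
Conditions: CuBr·SMe2 (10 mol%), TMSCl, THF, −78 °C; Et3N, cold aq. NaHCO3
Reagents that add atoms: chlorotrimethylsilane, C[Si](C)(C)Cl
Why: Copper-catalysed conjugate addition accelerated by TMSCl should deliver the vinyl group to C5a anti to the neighbouring isopropyl group (trans) and traps the enolate regiospecifically as its silyl enol ether.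

Step 4
Reactants: 6 trimethyl{[(3R,4R)-3-ethenyl-4-(propan-2-yl)cyclohex-1-en-1-yl]oxy}silane; 7 carbon dioxide
Product: 9 (1S,2R,3R)-2-ethenyl-6-oxo-3-(propan-2-yl)cyclohexane-1-carboxylic acid, via lithium enolate 8 (not isolated)
Conditions: MeLi, THF, 0 °C; CO2 (g), −78 °C; cold 1 M HCl; used at once
Reagents that add atoms: methyllithium, C[Li] (lithium of 8)
Why: Methyllithium cleaves the Si–O bond to the regiodefined lithium enolate, which is C-carboxylated anti to the vinyl group; C9a is in any case epimerisable and should settle all-equatorial, C1 trans to vinyl.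

Step 5
Reactants: 9 (1S,2R,3R)-2-ethenyl-6-oxo-3-(propan-2-yl)cyclohexane-1-carboxylic acid; 10 chloromethyl chlorosulfate
Product: 11 chloromethyl (1S,2R,3R)-2-ethenyl-6-oxo-3-(propan-2-yl)cyclohexane-1-carboxylate
Conditions: NaHCO3, n-Bu4NHSO4 (10 mol%), CH2Cl2/H2O, 0 °C → rt
Reagents that add atoms: none
Why: Phase-transfer O-alkylation of the carboxylate, with chlorosulfate as the far better leaving group than chloride, gives the chloromethyl ester, while bicarbonate is too weak to ionise the β-keto ester so its enol oxygen leaves the CH2Cl group alone.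

Step 6
Reactants: 11 chloromethyl (1S,2R,3R)-2-ethenyl-6-oxo-3-(propan-2-yl)cyclohexane-1-carboxylate
Product: 12 iodomethyl (1S,2R,3R)-2-ethenyl-6-oxo-3-(propan-2-yl)cyclohexane-1-carboxylate
Conditions: NaI, acetone, rt, dark
Reagents that add atoms: sodium iodide, [Na+].[I-]
Why: Finkelstein exchange, driven by precipitation of NaCl from acetone, makes the carbon–halogen bond readily reducible by SmI2.

Step 7
Reactants: 12 iodomethyl (1S,2R,3R)-2-ethenyl-6-oxo-3-(propan-2-yl)cyclohexane-1-carboxylate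
Product: 14 (3aS,6R,7R,7aS)-7-ethenyl-3a-hydroxy-6-(propan-2-yl)hexahydro-2-benzofuran-1(3H)-one, via acyloxymethylsamarium diiodide 13 (not isolated)
Conditions: 12 added slowly to SmI2 (2.5 equiv), THF, −78 °C → −20 °C; aq. NH4Cl
Reagents that add atoms: samarium diiodide, I[Sm]I (samarium and iodine of 13)
Why: Proposed new method: two single-electron transfers from divalent samarium cleave the C–I bond of 12 and give the acyloxymethyl organosamarium 13 (trivalent samarium), whose carbon adds to the C9 ketone three atoms away; a path through the samarium ketyl of the chelated keto ester would form the same bond. The closest known reaction types are the SmI2 intramolecular Barbier cyclisation of iodoalkyl ketones and β-keto esters and the Barbier-type use of alkoxymethyl halides with SmI2, or of acyloxymethyl zinc and copper reagents, to deliver a nucleophilic CH2O unit. The ring O–CH2–C9–C9a–C1 closes in the 5-exo-trig mode. The new centre C9 is set by the tether: with the ester equatorial on C9a the CH2 is delivered along the axial trajectory to the cis-fused lactone, because this closure only flattens the chair whereas the trans-fused γ-lactone, though not impossible, needs the six-membered ring to pucker further, so CH2 ends cis and the hydroxyl trans to C1. The step needs this facial selectivity and needs closure to outrun protonation of the carbon–samarium bond by the acidic C9a–H and simple reduction of the ketone; the short tether, the aprotic base-free medium and warming to −20 °C, which lets the ester turn from its preferred Z rotamer into the E rotamer required for closure, are meant to secure it.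

Step 8
Reactants: 14 (3aS,6R,7R,7aS)-7-ethenyl-3a-hydroxy-6-(propan-2-yl)hexahydro-2-benzofuran-1(3H)-one
Product: 17 (1S,2R,3R,6S)-6-({[tert-butyl(dimethyl)silyl]oxy}methyl)-2-ethenyl-6-hydroxy-3-(propan-2-yl)cyclohexane-1-carboxylic acid, via potassium carboxylate 15 (not isolated), via silyl ester 16 (not isolated)
Conditions: KOH, THF/H2O, rt; evaporate; TBSCl, imidazole, DMF (concentrated), rt; K2CO3, MeOH/H2O, 0 °C; citric acid to pH 5
Reagents that add atoms: potassium hydroxide, [K+].[OH-]; tert-butyl(chloro)dimethylsilane, CC(C)(C)[Si](C)(C)Cl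
Why: Saponification of the γ-lactone frees C1 and the CH2OH, and silylation of the primary hydroxyl and the carboxylate (tertiary hydroxyl inert) followed by mild cleavage of the labile silyl ester gives the acid in a form that cannot relactonise.

Step 9
Reactants: 17 (1S,2R,3R,6S)-6-({[tert-butyl(dimethyl)silyl]oxy}methyl)-2-ethenyl-6-hydroxy-3-(propan-2-yl)cyclohexane-1-carboxylic acid; 18 tert-butyl 2-(bromomethyl)prop-2-enoate
Product: 19 2-(tert-butoxycarbonyl)prop-2-en-1-yl (1S,2R,3R,6S)-6-({[tert-butyl(dimethyl)silyl]oxy}methyl)-2-ethenyl-6-hydroxy-3-(propan-2-yl)cyclohexane-1-carboxylate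
Conditions: K2CO3, DMF, 0 °C → rt
Reagents that add atoms: none
Why: Carboxylate O-alkylation by the allylic bromide (SN2 and SN2′ give the same ester) installs O2–C3, C4 and the C4 carboxyl, the tertiary hydroxyl not being alkylated under these conditions.

Step 10
Reactants: 19 2-(tert-butoxycarbonyl)prop-2-en-1-yl (1S,2R,3R,6S)-6-({[tert-butyl(dimethyl)silyl]oxy}methyl)-2-ethenyl-6-hydroxy-3-(propan-2-yl)cyclohexane-1-carboxylate
Product: 20 tert-butyl (5aS,6R,9S,9aS)-9-({[tert-butyl(dimethyl)silyl]oxy}methyl)-9-hydroxy-1-oxo-6-(propan-2-yl)-1,3,5a,6,7,8,9,9a-octahydro-2-benzoxepine-4-carboxylate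
Conditions: second-generation Hoveyda–Grubbs catalyst (10 mol%), toluene (2 mM), 80 °C, argon purge
Reagents that add atoms: none
Why: Ring-closing metathesis in which the alkylidene formed at the vinyl group should close onto the 1,1-disubstituted acrylate, held near by the trans-diequatorial arrangement, to give the endocyclic C4=C5 bond with loss of ethene.

Step 11
Reactants: 20 tert-butyl (5aS,6R,9S,9aS)-9-({[tert-butyl(dimethyl)silyl]oxy}methyl)-9-hydroxy-1-oxo-6-(propan-2-yl)-1,3,5a,6,7,8,9,9a-octahydro-2-benzoxepine-4-carboxylate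
Product: 22 (5aS,6R,9S,9aS)-9-({[tert-butyl(dimethyl)silyl]oxy}methyl)-1-oxo-6-(propan-2-yl)-9-[(trimethylsilyl)oxy]-1,3,5a,6,7,8,9,9a-octahydro-2-benzoxepine-4-carboxylic acid, via trimethylsilyl ester 21 (not isolated)
Conditions: TMSOTf, 2,6-lutidine, CH2Cl2, 0 °C → rt; pH 5 phosphate buffer
Reagents that add atoms: trimethylsilyl trifluoromethanesulfonate, C[Si](C)(C)OS(=O)(=O)C(F)(F)F
Why: Silyl triflate dealkylation of the tert-butyl ester (carbonyl silylation, loss of the tert-butyl cation as isobutene) spares the TBS ether and the lactone, caps the tertiary hydroxyl as its TMS ether, and the TMS ester falls to the acid on buffered work-up.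

Step 12
Reactants: 1 3-methylbutanal; 2 but-3-en-2-one
Product: 23 (2S)-5-oxo-2-(propan-2-yl)hexanal
Conditions: (S)-2-[methoxy(diphenyl)methyl]pyrrolidine (5 mol%), ethyl 3,4-dihydroxybenzoate (20 mol%), neat, 4 °C
Reagents that add atoms: none
Why: Enamine-catalysed Michael addition as in step 1, the enantiomeric catalyst being expected to give the S aldehyde.

Step 13
Reactants: 23 (2S)-5-oxo-2-(propan-2-yl)hexanal
Product: 24 (4S)-4-(propan-2-yl)cyclohex-2-en-1-one
Conditions: LiOH (cat.), i-PrOH, rt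
Reagents that add atoms: none
Why: Intramolecular aldol condensation as in step 2.

Step 14
Reactants: 24 (4S)-4-(propan-2-yl)cyclohex-2-en-1-one; 5 vinylmagnesium bromide
Product: 25 trimethyl{[(3S,4S)-3-ethenyl-4-(propan-2-yl)cyclohex-1-en-1-yl]oxy}silane
Conditions: CuBr·SMe2 (10 mol%), TMSCl, THF, −78 °C; Et3N, cold aq. NaHCO3
Reagents that add atoms: chlorotrimethylsilane, C[Si](C)(C)Cl
Why: Copper-catalysed conjugate addition anti to the isopropyl group with silyl trapping of the enolate, as in step 3.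

Step 15
Reactants: 25 trimethyl{[(3S,4S)-3-ethenyl-4-(propan-2-yl)cyclohex-1-en-1-yl]oxy}silane; 7 carbon dioxide
Product: 27 (1R,2S,3S)-2-ethenyl-6-oxo-3-(propan-2-yl)cyclohexane-1-carboxylic acid, via lithium enolate 26 (not isolated)
Conditions: MeLi, THF, 0 °C; CO2 (g), −78 °C; cold 1 M HCl; used at once
Reagents that add atoms: methyllithium, C[Li] (lithium of 26)
Why: Regiospecific enolate generation and C-carboxylation trans to the vinyl group, as in step 4.

Step 16
Reactants: 27 (1R,2S,3S)-2-ethenyl-6-oxo-3-(propan-2-yl)cyclohexane-1-carboxylic acid; 10 chloromethyl chlorosulfate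
Product: 28 chloromethyl (1R,2S,3S)-2-ethenyl-6-oxo-3-(propan-2-yl)cyclohexane-1-carboxylate
Conditions: NaHCO3, n-Bu4NHSO4 (10 mol%), CH2Cl2/H2O, 0 °C → rt
Reagents that add atoms: none
Why: Phase-transfer carboxylate O-alkylation with loss of chlorosulfate, as in step 5.

Step 17
Reactants: 28 chloromethyl (1R,2S,3S)-2-ethenyl-6-oxo-3-(propan-2-yl)cyclohexane-1-carboxylate
Product: 29 iodomethyl (1R,2S,3S)-2-ethenyl-6-oxo-3-(propan-2-yl)cyclohexane-1-carboxylate
Conditions: NaI, acetone, rt, dark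
Reagents that add atoms: sodium iodide, [Na+].[I-]
Why: Finkelstein exchange as in step 6.

Step 18
Reactants: 29 iodomethyl (1R,2S,3S)-2-ethenyl-6-oxo-3-(propan-2-yl)cyclohexane-1-carboxylate
Product: 31 (3aR,6S,7S,7aR)-7-ethenyl-3a-hydroxy-6-(propan-2-yl)hexahydro-2-benzofuran-1(3H)-one, via acyloxymethylsamarium diiodide 30 (not isolated)
Conditions: 29 added slowly to SmI2 (2.5 equiv), THF, −78 °C → −20 °C; aq. NH4Cl
Reagents that add atoms: samarium diiodide, I[Sm]I (samarium and iodine of 30)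
Why: Proposed new method: mirror image of step 7, in which divalent samarium reduces the C–I bond to the acyloxymethyl organosamarium 30 that closes 5-exo-trig on the C9 ketone to the cis-fused lactone (CH2 cis and hydroxyl trans to C1, enforced by the short ester tether), the closest known type being the SmI2 intramolecular Barbier cyclisation of iodoalkyl ketones and β-keto esters.

Step 19
Reactants: 31 (3aR,6S,7S,7aR)-7-ethenyl-3a-hydroxy-6-(propan-2-yl)hexahydro-2-benzofuran-1(3H)-one
Product: 34 (1R,2S,3S,6R)-6-({[tert-butyl(dimethyl)silyl]oxy}methyl)-2-ethenyl-6-hydroxy-3-(propan-2-yl)cyclohexane-1-carboxylic acid, via potassium carboxylate 32 (not isolated), via silyl ester 33 (not isolated)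
Conditions: KOH, THF/H2O, rt; evaporate; TBSCl, imidazole, DMF (concentrated), rt; K2CO3, MeOH/H2O, 0 °C; citric acid to pH 5
Reagents that add atoms: potassium hydroxide, [K+].[OH-]; tert-butyl(chloro)dimethylsilane, CC(C)(C)[Si](C)(C)Cl
Why: Lactone saponification, silylation and selective silyl ester cleavage as in step 8.

Step 20
Reactants: 34 (1R,2S,3S,6R)-6-({[tert-butyl(dimethyl)silyl]oxy}methyl)-2-ethenyl-6-hydroxy-3-(propan-2-yl)cyclohexane-1-carboxylic acid; 18 tert-butyl 2-(bromomethyl)prop-2-enoate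
Product: 35 2-(tert-butoxycarbonyl)prop-2-en-1-yl (1R,2S,3S,6R)-6-({[tert-butyl(dimethyl)silyl]oxy}methyl)-2-ethenyl-6-hydroxy-3-(propan-2-yl)cyclohexane-1-carboxylate
Conditions: K2CO3, DMF, 0 °C → rt
Reagents that add atoms: none
Why: Carboxylate O-alkylation by the allylic bromide as in step 9.

Step 21
Reactants: 35 2-(tert-butoxycarbonyl)prop-2-en-1-yl (1R,2S,3S,6R)-6-({[tert-butyl(dimethyl)silyl]oxy}methyl)-2-ethenyl-6-hydroxy-3-(propan-2-yl)cyclohexane-1-carboxylate
Product: 36 tert-butyl (5aR,6S,9R,9aR)-9-({[tert-butyl(dimethyl)silyl]oxy}methyl)-9-hydroxy-1-oxo-6-(propan-2-yl)-1,3,5a,6,7,8,9,9a-octahydro-2-benzoxepine-4-carboxylate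
Conditions: second-generation Hoveyda–Grubbs catalyst (10 mol%), toluene (2 mM), 80 °C, argon purge
Reagents that add atoms: none
Why: Ring-closing metathesis to the seven-membered lactone as in step 10.

Step 22
Reactants: 36 tert-butyl (5aR,6S,9R,9aR)-9-({[tert-butyl(dimethyl)silyl]oxy}methyl)-9-hydroxy-1-oxo-6-(propan-2-yl)-1,3,5a,6,7,8,9,9a-octahydro-2-benzoxepine-4-carboxylate
Product: 37 tert-butyl (5aR,6S,9R,9aR)-9-hydroxy-9-(hydroxymethyl)-1-oxo-6-(propan-2-yl)-1,3,5a,6,7,8,9,9a-octahydro-2-benzoxepine-4-carboxylate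
Conditions: HF·pyridine, pyridine, THF, 0 °C → rt
Reagents that add atoms: none
Why: Buffered fluoride desilylation frees the primary hydroxyl without forming an alkoxide that could attack the neighbouring C1 lactone, and leaves the tert-butyl ester untouched.

Step 23
Reactants: 22 (5aS,6R,9S,9aS)-9-({[tert-butyl(dimethyl)silyl]oxy}methyl)-1-oxo-6-(propan-2-yl)-9-[(trimethylsilyl)oxy]-1,3,5a,6,7,8,9,9a-octahydro-2-benzoxepine-4-carboxylic acid; 37 tert-butyl (5aR,6S,9R,9aR)-9-hydroxy-9-(hydroxymethyl)-1-oxo-6-(propan-2-yl)-1,3,5a,6,7,8,9,9a-octahydro-2-benzoxepine-4-carboxylate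
Product: 38 protected heterodimer ester (half A carrying OTMS and CH2OTBS; half B carrying the tert-butyl ester and free tertiary hydroxyl)
Conditions: EDC·HCl, DMAP (20 mol%), CH2Cl2, 0 °C → rt
Reagents that add atoms: none
Why: Steglich esterification in which the carbodiimide-activated acid acylates the only reactive hydroxyl present, the primary CH2OH of 37 (the tertiary carbinol does not react), joining the two mirror-image halves.

Step 24
Reactants: 38 protected heterodimer ester
Product: 39 CNP0340505.1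
Conditions: TFA/CH2Cl2/H2O (10:10:1), 0 °C → rt
Reagents that add atoms: none
Why: Acidolysis removes the tert-butyl ester (as isobutene) and both silyl ethers in one operation, while the lactones, the linking ester and the tertiary alcohols, whose ionisation is disfavoured by the adjacent oxygenated and carbonyl-bearing carbons, should survive.

**Compound list**

1 | 3-methylbutanal | CC(C)CC=O | starting material
2 | but-3-en-2-one | CC(=O)C=C | starting material
3 | (2R)-5-oxo-2-(propan-2-yl)hexanal | CC(C)[C@@H](CCC(C)=O)C=O | intermediate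
4 | (4R)-4-(propan-2-yl)cyclohex-2-en-1-one | CC(C)[C@H]1CCC(=O)C=C1 | intermediate
5 | vinylmagnesium bromide | C=C[Mg]Br | starting material
6 | trimethyl{[(3R,4R)-3-ethenyl-4-(propan-2-yl)cyclohex-1-en-1-yl]oxy}silane (vinyl trans to isopropyl) | CC(C)[C@H]1CCC(O[Si](C)(C)C)=C[C@@H]1C=C | intermediate
7 | carbon dioxide | O=C=O | starting material
8 | lithium (3R,4R)-3-ethenyl-4-(propan-2-yl)cyclohex-1-en-1-olate | CC(C)[C@H]1CCC(O[Li])=C[C@@H]1C=C | intermediate (not isolated)
9 | (1S,2R,3R)-2-ethenyl-6-oxo-3-(propan-2-yl)cyclohexane-1-carboxylic acid (all-trans) | CC(C)[C@H]1CCC(=O)[C@@H](C(=O)O)[C@@H]1C=C | intermediate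
10 | chloromethyl chlorosulfate | ClCOS(=O)(=O)Cl | starting material
11 | chloromethyl (1S,2R,3R)-2-ethenyl-6-oxo-3-(propan-2-yl)cyclohexane-1-carboxylate | CC(C)[C@H]1CCC(=O)[C@@H](C(=O)OCCl)[C@@H]1C=C | intermediate
12 | iodomethyl (1S,2R,3R)-2-ethenyl-6-oxo-3-(propan-2-yl)cyclohexane-1-carboxylate | CC(C)[C@H]1CCC(=O)[C@@H](C(=O)OCI)[C@@H]1C=C | intermediate
13 | ({[(1S,2R,3R)-2-ethenyl-6-oxo-3-(propan-2-yl)cyclohexane-1-carbonyl]oxy}methyl)samarium diiodide | CC(C)[C@H]1CCC(=O)[C@@H](C(=O)OC[Sm](I)I)[C@@H]1C=C | intermediate (not isolated)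
14 | (3aS,6R,7R,7aS)-7-ethenyl-3a-hydroxy-6-(propan-2-yl)hexahydro-2-benzofuran-1(3H)-one (cis-fused; hydroxyl trans to C1) | CC(C)[C@H]1CC[C@@]2(O)COC(=O)[C@H]2[C@@H]1C=C | intermediate
15 | potassium (1S,2R,3R,6S)-2-ethenyl-6-hydroxy-6-(hydroxymethyl)-3-(propan-2-yl)cyclohexane-1-carboxylate | CC(C)[C@H]1CC[C@@](O)(CO)[C@@H](C(=O)[O-])[C@@H]1C=C.[K+] | intermediate (not isolated)
16 | tert-butyl(dimethyl)silyl (1S,2R,3R,6S)-6-({[tert-butyl(dimethyl)silyl]oxy}methyl)-2-ethenyl-6-hydroxy-3-(propan-2-yl)cyclohexane-1-carboxylate | CC(C)[C@H]1CC[C@@](O)(CO[Si](C)(C)C(C)(C)C)[C@@H](C(=O)O[Si](C)(C)C(C)(C)C)[C@@H]1C=C | intermediate (not isolated)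
17 | (1S,2R,3R,6S)-6-({[tert-butyl(dimethyl)silyl]oxy}methyl)-2-ethenyl-6-hydroxy-3-(propan-2-yl)cyclohexane-1-carboxylic acid | CC(C)[C@H]1CC[C@@](O)(CO[Si](C)(C)C(C)(C)C)[C@@H](C(=O)O)[C@@H]1C=C | intermediate
18 | tert-butyl 2-(bromomethyl)prop-2-enoate | C=C(CBr)C(=O)OC(C)(C)C | starting material
19 | 2-(tert-butoxycarbonyl)prop-2-en-1-yl (1S,2R,3R,6S)-6-({[tert-butyl(dimethyl)silyl]oxy}methyl)-2-ethenyl-6-hydroxy-3-(propan-2-yl)cyclohexane-1-carboxylate | CC(C)[C@H]1CC[C@@](O)(CO[Si](C)(C)C(C)(C)C)[C@@H](C(=O)OCC(=C)C(=O)OC(C)(C)C)[C@@H]1C=C | intermediate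
20 | tert-butyl (5aS,6R,9S,9aS)-9-({[tert-butyl(dimethyl)silyl]oxy}methyl)-9-hydroxy-1-oxo-6-(propan-2-yl)-1,3,5a,6,7,8,9,9a-octahydro-2-benzoxepine-4-carboxylate | CC(C)[C@H]1CC[C@@](O)(CO[Si](C)(C)C(C)(C)C)[C@H]2C(=O)OCC(C(=O)OC(C)(C)C)=C[C@H]12 | intermediate
21 | trimethylsilyl (5aS,6R,9S,9aS)-9-({[tert-butyl(dimethyl)silyl]oxy}methyl)-1-oxo-6-(propan-2-yl)-9-[(trimethylsilyl)oxy]-1,3,5a,6,7,8,9,9a-octahydro-2-benzoxepine-4-carboxylate | CC(C)[C@H]1CC[C@@](O[Si](C)(C)C)(CO[Si](C)(C)C(C)(C)C)[C@H]2C(=O)OCC(C(=O)O[Si](C)(C)C)=C[C@H]12 | intermediate (not isolated)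
22 | (5aS,6R,9S,9aS)-9-({[tert-butyl(dimethyl)silyl]oxy}methyl)-1-oxo-6-(propan-2-yl)-9-[(trimethylsilyl)oxy]-1,3,5a,6,7,8,9,9a-octahydro-2-benzoxepine-4-carboxylic acid | CC(C)[C@H]1CC[C@@](O[Si](C)(C)C)(CO[Si](C)(C)C(C)(C)C)[C@H]2C(=O)OCC(C(=O)O)=C[C@H]12 | intermediate
23 | (2S)-5-oxo-2-(propan-2-yl)hexanal | CC(C)[C@H](CCC(C)=O)C=O | intermediate
24 | (4S)-4-(propan-2-yl)cyclohex-2-en-1-one | CC(C)[C@@H]1CCC(=O)C=C1 | intermediate
25 | trimethyl{[(3S,4S)-3-ethenyl-4-(propan-2-yl)cyclohex-1-en-1-yl]oxy}silane | CC(C)[C@@H]1CCC(O[Si](C)(C)C)=C[C@H]1C=C | intermediate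
26 | lithium (3S,4S)-3-ethenyl-4-(propan-2-yl)cyclohex-1-en-1-olate | CC(C)[C@@H]1CCC(O[Li])=C[C@H]1C=C | intermediate (not isolated)
27 | (1R,2S,3S)-2-ethenyl-6-oxo-3-(propan-2-yl)cyclohexane-1-carboxylic acid | CC(C)[C@@H]1CCC(=O)[C@H](C(=O)O)[C@H]1C=C | intermediate
28 | chloromethyl (1R,2S,3S)-2-ethenyl-6-oxo-3-(propan-2-yl)cyclohexane-1-carboxylate | CC(C)[C@@H]1CCC(=O)[C@H](C(=O)OCCl)[C@H]1C=C | intermediate
29 | iodomethyl (1R,2S,3S)-2-ethenyl-6-oxo-3-(propan-2-yl)cyclohexane-1-carboxylate | CC(C)[C@@H]1CCC(=O)[C@H](C(=O)OCI)[C@H]1C=C | intermediate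
30 | ({[(1R,2S,3S)-2-ethenyl-6-oxo-3-(propan-2-yl)cyclohexane-1-carbonyl]oxy}methyl)samarium diiodide | CC(C)[C@@H]1CCC(=O)[C@H](C(=O)OC[Sm](I)I)[C@H]1C=C | intermediate (not isolated)
31 | (3aR,6S,7S,7aR)-7-ethenyl-3a-hydroxy-6-(propan-2-yl)hexahydro-2-benzofuran-1(3H)-one | CC(C)[C@@H]1CC[C@]2(O)COC(=O)[C@@H]2[C@H]1C=C | intermediate
32 | potassium (1R,2S,3S,6R)-2-ethenyl-6-hydroxy-6-(hydroxymethyl)-3-(propan-2-yl)cyclohexane-1-carboxylate | CC(C)[C@@H]1CC[C@](O)(CO)[C@H](C(=O)[O-])[C@H]1C=C.[K+] | intermediate (not isolated)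
33 | tert-butyl(dimethyl)silyl (1R,2S,3S,6R)-6-({[tert-butyl(dimethyl)silyl]oxy}methyl)-2-ethenyl-6-hydroxy-3-(propan-2-yl)cyclohexane-1-carboxylate | CC(C)[C@@H]1CC[C@](O)(CO[Si](C)(C)C(C)(C)C)[C@H](C(=O)O[Si](C)(C)C(C)(C)C)[C@H]1C=C | intermediate (not isolated)
34 | (1R,2S,3S,6R)-6-({[tert-butyl(dimethyl)silyl]oxy}methyl)-2-ethenyl-6-hydroxy-3-(propan-2-yl)cyclohexane-1-carboxylic acid | CC(C)[C@@H]1CC[C@](O)(CO[Si](C)(C)C(C)(C)C)[C@H](C(=O)O)[C@H]1C=C | intermediate
35 | 2-(tert-butoxycarbonyl)prop-2-en-1-yl (1R,2S,3S,6R)-6-({[tert-butyl(dimethyl)silyl]oxy}methyl)-2-ethenyl-6-hydroxy-3-(propan-2-yl)cyclohexane-1-carboxylate | CC(C)[C@@H]1CC[C@](O)(CO[Si](C)(C)C(C)(C)C)[C@H](C(=O)OCC(=C)C(=O)OC(C)(C)C)[C@H]1C=C | intermediate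
36 | tert-butyl (5aR,6S,9R,9aR)-9-({[tert-butyl(dimethyl)silyl]oxy}methyl)-9-hydroxy-1-oxo-6-(propan-2-yl)-1,3,5a,6,7,8,9,9a-octahydro-2-benzoxepine-4-carboxylate | CC(C)[C@@H]1CC[C@](O)(CO[Si](C)(C)C(C)(C)C)[C@@H]2C(=O)OCC(C(=O)OC(C)(C)C)=C[C@@H]12 | intermediate
37 | tert-butyl (5aR,6S,9R,9aR)-9-hydroxy-9-(hydroxymethyl)-1-oxo-6-(propan-2-yl)-1,3,5a,6,7,8,9,9a-octahydro-2-benzoxepine-4-carboxylate | CC(C)[C@@H]1CC[C@](O)(CO)[C@@H]2C(=O)OCC(C(=O)OC(C)(C)C)=C[C@@H]12 | intermediate
38 | tert-butyl (5aR,6S,9R,9aR)-9-({[(5aS,6R,9S,9aS)-9-({[tert-butyl(dimethyl)silyl]oxy}methyl)-1-oxo-6-(propan-2-yl)-9-[(trimethylsilyl)oxy]-1,3,5a,6,7,8,9,9a-octahydro-2-benzoxepine-4-carbonyl]oxy}methyl)-9-hydroxy-1-oxo-6-(propan-2-yl)-1,3,5a,6,7,8,9,9a-octahydro-2-benzoxepine-4-carboxylate | CC(C)[C@H]1CC[C@@](O[Si](C)(C)C)(CO[Si](C)(C)C(C)(C)C)[C@H]2C(=O)OCC(C(=O)OC[C@@]3(O)CC[C@@H](C(C)C)[C@@H]4C=C(C(=O)OC(C)(C)C)COC(=O)[C@H]43)=C[C@H]12 | intermediate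
39 | CNP0340505.1, (5aR,6S,9R,9aR)-9-hydroxy-9-({[(5aS,6R,9S,9aS)-9-hydroxy-9-(hydroxymethyl)-1-oxo-6-(propan-2-yl)-1,3,5a,6,7,8,9,9a-octahydro-2-benzoxepine-4-carbonyl]oxy}methyl)-1-oxo-6-(propan-2-yl)-1,3,5a,6,7,8,9,9a-octahydro-2-benzoxepine-4-carboxylic acid | CC(C)[C@H]1CC[C@@](O)(CO)[C@H]2C(=O)OCC(C(=O)OC[C@@]3(O)CC[C@@H](C(C)C)[C@@H]4C=C(C(=O)O)COC(=O)[C@H]43)=C[C@H]12 | target

**Step count and risk**

Total step count: 24. Longest linear sequence: 13 steps (steps 1–11, 23, 24; the half B branch, steps 12–22, 23, 24, is of equal length).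

Steps most likely to fail:

1. Step 7 (proposed new method). The organosamarium 13 is formed in the preferred Z rotamer of the ester, from which C9 is out of reach. If rotation to the E rotamer is slower than protonation of the carbon–samarium bond by the acidic C9a–H of a second molecule, or than electron transfer to the chelated keto group, the outcome is demetalation to the methyl ester and ketone reduction or pinacol coupling instead of ring closure. Fallback by known chemistry, setting out from 6 and returning at 14: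
   - Mukaiyama aldol hydroxymethylation of 6 with aqueous formaldehyde and Yb(OTf)3 in THF should give the all-trans β-hydroxy ketone (2R,3R,4R)-3-ethenyl-2-(hydroxymethyl)-4-(propan-2-yl)cyclohexan-1-one F1.
   - Silylation (TBSCl, imidazole, DMF) gives its silyl ether F2.
   - Corey–Chaykovsky reaction with dimethylsulfonium methylide (Me3SI, KN(SiMe3)2, THF, −10 °C), whose kinetic axial attack places the CH2 axial and cis to the C9a substituent and the oxygen equatorial, gives the spiro-epoxide F3.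
   - Buffered desilylation (TBAF, AcOH, THF) frees the epoxy alcohol F4.
   - Oxidation with TEMPO and PhI(OAc)2 in aqueous MeCN gives the epoxy acid F5, whose carboxyl opens the epoxide at its CH2 carbon (5-exo-tet, catalytic camphorsulfonic acid) to give 14.

2. Step 18 (proposed new method). The same process as in step 7 may intervene on the enantiomer: protonation or ketone reduction outrunning the rotamer change needed for closure. Fallback by the same known sequence in mirror image, setting out from 25 and returning at 31: hydroxymethylation to (2S,3S,4S)-3-ethenyl-2-(hydroxymethyl)-4-(propan-2-yl)cyclohexan-1-one F6, silylation to its silyl ether F7, axial Corey–Chaykovsky epoxidation to the enantiomeric spiro-epoxide F8, buffered desilylation to the epoxy alcohol F9, and TEMPO/PhI(OAc)2 oxidation to the epoxy acid F10, which lactonises by epoxide opening to 31.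

3. Step 10. The acyclic ester of 19 prefers the Z rotamer that holds the two alkenes apart, and the ruthenium alkylidene formed at the hindered vinyl group must engage a 1,1-disubstituted electron-poor alkene, so intermolecular metathesis to oligomers or catalyst decay may outrun closure of the seven-membered ring. Fallback by olefination instead of metathesis, setting out from 17 and returning at 20:
   - Ozonolysis (O3, CH2Cl2/MeOH, −78 °C; Me2S) converts the vinyl group into the C5 aldehyde, giving (1S,2R,3R,6S)-6-({[tert-butyl(dimethyl)silyl]oxy}methyl)-2-formyl-6-hydroxy-3-(propan-2-yl)cyclohexane-1-carboxylic acid F11.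
   - With Cs2CO3 and tert-butyl 2-(diethoxyphosphoryl)prop-2-enoate in THF the carboxylate adds in an oxa-Michael fashion to give the 2-(tert-butoxycarbonyl)-2-(diethoxyphosphoryl)ethyl ester F12, whose phosphonate anion closes onto the aldehyde by intramolecular Horner–Wadsworth–Emmons reaction to 20.
   - Step 21 is the same closure on the enantiomer and would be replaced in the same way, setting out from 34 through the aldehyde acid F13 and the phosphonate ester F14 and returning at 36.

Further compounds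
F1 | step 7 | (2R,3R,4R)-3-ethenyl-2-(hydroxymethyl)-4-(propan-2-yl)cyclohexan-1-one | CC(C)[C@H]1CCC(=O)[C@@H](CO)[C@@H]1C=C
F2 | step 7 | (2R,3R,4R)-2-({[tert-butyl(dimethyl)silyl]oxy}methyl)-3-ethenyl-4-(propan-2-yl)cyclohexan-1-one | CC(C)[C@H]1CCC(=O)[C@@H](CO[Si](C)(C)C(C)(C)C)[C@@H]1C=C
F3 | step 7 | 4-({[tert-butyl(dimethyl)silyl]oxy}methyl)-5-ethenyl-6-(propan-2-yl)-1-oxaspiro[2.5]octane, epoxide CH2 cis to the silyloxymethyl group, hand of half A | CC(C)[C@H]1CC[C@@]2(CO2)[C@@H](CO[Si](C)(C)C(C)(C)C)[C@@H]1C=C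
F4 | step 7 | [5-ethenyl-6-(propan-2-yl)-1-oxaspiro[2.5]octan-4-yl]methanol, hand of half A | CC(C)[C@H]1CC[C@@]2(CO2)[C@@H](CO)[C@@H]1C=C
F5 | step 7 | 5-ethenyl-6-(propan-2-yl)-1-oxaspiro[2.5]octane-4-carboxylic acid, hand of half A | CC(C)[C@H]1CC[C@@]2(CO2)[C@@H](C(=O)O)[C@@H]1C=C
F6 | step 18 | (2S,3S,4S)-3-ethenyl-2-(hydroxymethyl)-4-(propan-2-yl)cyclohexan-1-one | CC(C)[C@@H]1CCC(=O)[C@H](CO)[C@H]1C=C
F7 | step 18 | (2S,3S,4S)-2-({[tert-butyl(dimethyl)silyl]oxy}methyl)-3-ethenyl-4-(propan-2-yl)cyclohexan-1-one | CC(C)[C@@H]1CCC(=O)[C@H](CO[Si](C)(C)C(C)(C)C)[C@H]1C=C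
F8 | step 18 | enantiomer of F3 | CC(C)[C@@H]1CC[C@]2(CO2)[C@H](CO[Si](C)(C)C(C)(C)C)[C@H]1C=C
F9 | step 18 | enantiomer of F4 | CC(C)[C@@H]1CC[C@]2(CO2)[C@H](CO)[C@H]1C=C
F10 | step 18 | enantiomer of F5 | CC(C)[C@@H]1CC[C@]2(CO2)[C@H](C(=O)O)[C@H]1C=C
F11 | step 10 | (1S,2R,3R,6S)-6-({[tert-butyl(dimethyl)silyl]oxy}methyl)-2-formyl-6-hydroxy-3-(propan-2-yl)cyclohexane-1-carboxylic acid | CC(C)[C@H]1CC[C@@](O)(CO[Si](C)(C)C(C)(C)C)[C@@H](C(=O)O)[C@@H]1C=O
F12 | step 10 | 2-(tert-butoxycarbonyl)-2-(diethoxyphosphoryl)ethyl ester of F11 | CC(C)[C@H]1CC[C@@](O)(CO[Si](C)(C)C(C)(C)C)[C@@H](C(=O)OCC(C(=O)OC(C)(C)C)P(=O)(OCC)OCC)[C@@H]1C=O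
F13 | step 21 | (1R,2S,3S,6R)-6-({[tert-butyl(dimethyl)silyl]oxy}methyl)-2-formyl-6-hydroxy-3-(propan-2-yl)cyclohexane-1-carboxylic acid | CC(C)[C@@H]1CC[C@](O)(CO[Si](C)(C)C(C)(C)C)[C@H](C(=O)O)[C@H]1C=O
F14 | step 21 | 2-(tert-butoxycarbonyl)-2-(diethoxyphosphoryl)ethyl ester of F13 | CC(C)[C@@H]1CC[C@](O)(CO[Si](C)(C)C(C)(C)C)[C@H](C(=O)OCC(C(=O)OC(C)(C)C)P(=O)(OCC)OCC)[C@H]1C=O
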